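(The data were computed for an exercise.)

In the west run 1.0 % of the D is left at 5.00 h, yet Z stands at 17.9 %. So the spent D went more than one way, and what you want is a ratio of two amounts built up so far: D gone into Z against D gone into everything else. Call it the split: Z divided by the D spent on other things, which is the charge less Z less the D left.

in all of them: E 7.1 mM (held)
- west: D 0.050 M; Q 0.25 mol%; run made earlier
- north: D 0.050 M; Q 0.57 mol%; run made earlier
- north-west: D 0.10 M; Q 0.38 mol%; run made earlier
- flask: D 0.050 M; Q 0.38 mol%; time 4.0 h

- west (time / h: Z / %, D / %): 0.417: 10.5, 24.2; 1.33: 16.2, 6.7; 2.00: 16.6, 3.9; 3.00: 17.0, 2.1; 5.00: 17.9, 1.0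
- north (time / h: Z / %, D / %): 1.00: 28.0, 7.1; 2.00: 30.1, 2.5; 3.00: 29.7, 1.3; 4.00: 30.6, 1.1; 5.00: 31.0, 0.9
- north-west (time / h: Z / %, D / %): 0.417: 20.4, 12.0; 0.667: 22.5, 7.4; 1.33: 24.2, 3.1; 2.50: 24.3, 1.1; 5.00: 24.7, 0.7

(standard deviation of a reading: 0.3 percentage points)

- at the start none of E is in solution

- midnight: doubling the amount of Q, all else as stated
- dusk: doubling the transfer coefficient of E, all else as stated
- spring: doubling the saturation concentration of E, all else as stated

- the Z standing at 4.0 h, as a percentage of the D charged
- the change that raises the amount of Z at 4.0 h, in percent of the D charged most ("none" if none brings more than 2 percentage points) (midnight / dusk / spring / none)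
- amount of Z at 4.0 h, in percent of the D charged, after midnight

West run, last reading: 0.221

North run, last reading: 0.455

North-west run, last reading: 0.331

From west to north the split grows 2.06-fold while the loading grows 2.28-fold, so I take it as roughly proportional to Q. The north-west run, at 0.10 M of D, suggests that [D] matters little at fixed loading.

Split of the flask: 0.313

Z at 4.0 h, with D left as in the north run at that time: 23.6 %

The forecast gives 24 % (23 % to 25 %), names midnight as the best change and gives 36.5 % (33.5 % to 40 %) after it, holding that “Q sets how much D is channelled to Z”.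

The flask gives 23.7 %, the best change is midnight, and Z after it is 36.2 %.

    E ⇌ J, rate k1*(csat - [J]) (kL = 0.150 s⁻¹)
    D + J + Q → Q + Z (k = 170 M⁻² s⁻¹)
    D + J → L (k = 0.00970 M⁻¹ s⁻¹)
    2 D → X (k = 0.0150 M⁻¹ s⁻¹)
    Q + Z → G (k = 0.0140 M⁻¹ s⁻¹)

In the flask, half of the turnover into X was done by 0.103 h, and at 0.400 h D stood at 23.9 %, X at 56.6 % and Z at 14.9 %. By 4.00 h D was down to 1.11 %, with X at 65.9 % and Z at 23.7 %, a split of 0.315. Scaled to 0.23 mol% of Q, the split becomes 0.190, which means 15.7 % Z; that neighbour flask holds 16.7 % Z beside 71.9 % X.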